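**Assumptions.** The target is drawn as the free guanidine; the last step delivers its HBr salt, which is neutralised in the workup. The sense of induction of the chiral Ir catalyst in Step 2 cannot be predicted for this new substrate class, so the ligand antipode that gives (1S,6R)-3 is used (both antipodes are available).

## Retrosynthetic overview

1. C–S: agelasidine C (14) ⇒ diterpenyl allylic bromide 11 + hypotaurocyamine 13 (sulfinate S-alkylation).
2. C(sp3)–C(sp3): 11 ⇒ neopentyl iodide 5 (as its Grignard) + 8-bromogeranyl TBS ether 9 (Cu-catalysed allylic coupling).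
3. Both stereocentres: 5 ⇒ acid 3 ⇒ prochiral diene acid 2, by an enantioselective carboxylate-directed mono-hydrogenation that differentiates the two enantiotopic ring olefins.
4. 2 ⇒ 2,6-dimethylbenzoic acid (1) by Birch reductive methylation.
5. Rings: the single carbocycle is the benzene ring of 1 carried through; no ring-forming step.

## Route

**Step 1**
Reactants: 1, 2,6-dimethylbenzoic acid
Product: 2, 1,2,6-trimethylcyclohexa-2,5-diene-1-carboxylic acid (achiral, Cs-symmetric)
Conditions: Li (3 equiv), NH3(l)/THF, −78 °C; then MeI (excess), −78 °C → rt; H3O+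
Reagents that add atoms: iodomethane, CI
Why: Birch reductive alkylation; the benzoate is reduced to the 1,4-dihydro dianion with both methyls left on sp2 carbons, and the carboxylate-bearing central carbon of the cyclohexadienyl anion is methylated, giving the quaternary carbon with no stereocentre yet.

**Step 2 (key step)**
Reactants: 2, 1,2,6-trimethylcyclohexa-2,5-diene-1-carboxylic acid
Product: 3, (1S,6R)-1,2,6-trimethylcyclohex-2-ene-1-carboxylic acid (6-Me cis to 1-Me; 6-H cis to CO2H)
Conditions: [Ir(cod)(chiral spiro phosphine–oxazoline, SIPHOX type)]BArF (1 mol%), H2 (about 6 atm, stopped at 1.0 equiv uptake), Cs2CO3 (0.5 equiv), MeOH, 25 °C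
Reagents that add atoms: none (H2 only)
Why: Proposed new method: the carboxylate binds the cationic Ir dihydride and both hydrogens are delivered to the β,γ-olefin on the carboxylate face, which fixes the new C–H cis to CO2H and hence the two methyls cis; the chiral P,N pocket selects one of the two enantiotopic olefins, which sets the quaternary centre. Over-reduction drains mainly the minor enantiomer to the meso saturated acid and so raises ee. The closest known reaction types are carboxy-directed Ir/spiro-P,N asymmetric hydrogenation of β,γ-unsaturated acids, Crabtree-type directed hydrogenation, and Ir-catalysed asymmetric hydrogenation of Birch 1,4-dienes.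

**Step 3**
Reactants: 3, (1S,6R)-1,2,6-trimethylcyclohex-2-ene-1-carboxylic acid
Product: 4, [(1S,6R)-1,2,6-trimethylcyclohex-2-en-1-yl]methanol
Conditions: LiAlH4, THF, 0 °C → reflux
Reagents that add atoms: none
Why: Hydride reduction of a hindered acid to the neopentyl alcohol; the isolated trisubstituted olefin and both non-epimerisable stereocentres are untouched.

**Step 4**
Reactants: 4, [(1S,6R)-1,2,6-trimethylcyclohex-2-en-1-yl]methanol
Product: 5, (5R,6S)-6-(iodomethyl)-1,5,6-trimethylcyclohex-1-ene
Conditions: PPh3, I2, imidazole, PhMe, 90 °C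
Reagents that add atoms: iodine, II
Why: Appel/Garegg–Samuelsson iodination; SN2 displacement of the alkoxyphosphonium by iodide works on neopentyl primary alcohols on heating under non-ionising conditions, and no stereocentre is involved.

**Step 5**
Reactants: 6, geraniol
Product: 7, tert-butyl{[(2E)-3,7-dimethylocta-2,6-dien-1-yl]oxy}dimethylsilane
Conditions: TBSCl, imidazole, CH2Cl2, rt
Reagents that add atoms: tert-butyldimethylsilyl chloride, CC(C)(C)[Si](C)(C)Cl
Why: Standard silylation; protects the allylic alcohol against the organometallic coupling.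

**Step 6**
Reactants: 7, geranyl TBS ether
Product: 8, (2E,6E)-8-[(tert-butyldimethylsilyl)oxy]-2,6-dimethylocta-2,6-dien-1-ol
Conditions: SeO2 (cat.), t-BuOOH, salicylic acid (cat.), CH2Cl2, 0 °C → rt; then NaBH4, MeOH (returns over-oxidised enal)
Reagents that add atoms: tert-butyl hydroperoxide, CC(C)(C)OO; selenium dioxide, O=[Se]=O
Why: Sharpless SeO2 allylic oxidation (ene/[2,3] sequence) is selective for the (E)-methyl of the electron-rich terminal olefin; the 2,3-olefin is deactivated by the allylic oxygen.

**Step 7**
Reactants: 8, (2E,6E)-8-[(tert-butyldimethylsilyl)oxy]-2,6-dimethylocta-2,6-dien-1-ol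
Product: 9, tert-butyl{[(2E,6E)-8-bromo-3,7-dimethylocta-2,6-dien-1-yl]oxy}dimethylsilane
Conditions: CBr4, PPh3, CH2Cl2, 0 °C
Reagents that add atoms: carbon tetrabromide, BrC(Br)(Br)Br
Why: Appel bromination of a primary allylic alcohol under neutral conditions; E geometry is retained and the TBS ether survives.

**Step 8**
Reactants: 5, (5R,6S)-6-(iodomethyl)-1,5,6-trimethylcyclohex-1-ene; 9, 8-bromogeranyl TBS ether
Product: 10, tert-butyl{[(2E,6E)-3,7-dimethyl-9-[(1S,6R)-1,2,6-trimethylcyclohex-2-en-1-yl]nona-2,6-dien-1-yl]oxy}dimethylsilane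
Conditions: 5, t-BuLi (2.1 equiv), Et2O/pentane, −78 °C; MgBr2·OEt2; then 9, Li2CuCl4 (5 mol%), THF, −78 → 0 °C
Reagents that add atoms: none
Why: Li–I exchange gives the neopentyl-lithium without radical intermediates (kept at −78 °C to avoid a homoallyl/cyclopropylcarbinyl 1,2-vinyl shift); after transmetalation to Mg, Kochi–Schlosser Cu-catalysed coupling with the primary allylic bromide proceeds α-selectively (SN2) with retention of the E olefin.

**Step 9**
Reactants: 10, coupled TBS ether
Product: 11, (5R,6S)-6-[(3E,7E)-9-bromo-3,7-dimethylnona-3,7-dien-1-yl]-1,5,6-trimethylcyclohex-1-ene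
Conditions: Ph3PBr2, CH2Cl2, 0 °C → rt
Reagents that add atoms: triphenylphosphine dibromide, BrP(Br)(c1ccccc1)(c1ccccc1)c1ccccc1
Why: Direct Appel-type exchange of a silyl ether for bromide via the alkoxyphosphonium, under neutral conditions; this avoids a separate deprotection and gives the primary (E)-allylic bromide without acid-induced polyene cyclisation.

**Step 10**
Reactants: 12, hypotaurine (2-aminoethanesulfinic acid)
Product: 13, hypotaurocyamine (2-guanidinoethanesulfinic acid, zwitterion)
Conditions: 1H-pyrazole-1-carboxamidine·HCl, Na2CO3, H2O, rt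
Reagents that add atoms: 1H-pyrazole-1-carboxamidine hydrochloride, Cl.NC(=N)n1cccn1
Why: Amidine transfer to the primary amine (guanylation) with loss of pyrazole; the sulfinate is inert to the reagent.

**Step 11**
Reactants: 11, diterpenyl allylic bromide; 13, hypotaurocyamine
Product: 14, agelasidine C, 2-[2-({(2E,6E)-3,7-dimethyl-9-[(1S,6R)-1,2,6-trimethylcyclohex-2-en-1-yl]nona-2,6-dien-1-yl}sulfonyl)ethyl]guanidine
Conditions: DMF/H2O (about 5:1), 25–40 °C; then neutralise the guanidinium bromide (basic ion-exchange resin or 1 equiv NaOMe)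
Reagents that add atoms: none
Why: SN2 S-alkylation of the soft sulfinate by the primary allylic bromide gives the sulfone; the guanidine is protonated in the zwitterion and so does not compete, and E geometry and both stereocentres are unaffected.

## Compound list

1 | 2,6-dimethylbenzoic acid | Cc1cccc(C)c1C(=O)O | starting material
2 | 1,2,6-trimethylcyclohexa-2,5-diene-1-carboxylic acid | CC1=CCC=C(C)C1(C)C(=O)O | intermediate
3 | (1S,6R)-1,2,6-trimethylcyclohex-2-ene-1-carboxylic acid | CC1=CCC[C@@H](C)[C@]1(C)C(=O)O | intermediate
4 | [(1S,6R)-1,2,6-trimethylcyclohex-2-en-1-yl]methanol | CC1=CCC[C@@H](C)[C@]1(C)CO | intermediate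
5 | (5R,6S)-6-(iodomethyl)-1,5,6-trimethylcyclohex-1-ene | CC1=CCC[C@@H](C)[C@]1(C)CI | intermediate
6 | geraniol | CC(C)=CCC/C(C)=C/CO | starting material
7 | geranyl TBS ether | CC(C)=CCC/C(C)=C/CO[Si](C)(C)C(C)(C)C | intermediate
8 | (2E,6E)-8-[(tert-butyldimethylsilyl)oxy]-2,6-dimethylocta-2,6-dien-1-ol | OC/C(C)=C/CC/C(C)=C/CO[Si](C)(C)C(C)(C)C | intermediate
9 | tert-butyl{[(2E,6E)-8-bromo-3,7-dimethylocta-2,6-dien-1-yl]oxy}dimethylsilane | BrC/C(C)=C/CC/C(C)=C/CO[Si](C)(C)C(C)(C)C | intermediate
10 | tert-butyl{[(2E,6E)-3,7-dimethyl-9-[(1S,6R)-1,2,6-trimethylcyclohex-2-en-1-yl]nona-2,6-dien-1-yl]oxy}dimethylsilane | CC1=CCC[C@@H](C)[C@]1(C)CC/C(C)=C/CC/C(C)=C/CO[Si](C)(C)C(C)(C)C | intermediate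
11 | (5R,6S)-6-[(3E,7E)-9-bromo-3,7-dimethylnona-3,7-dien-1-yl]-1,5,6-trimethylcyclohex-1-ene | CC1=CCC[C@@H](C)[C@]1(C)CC/C(C)=C/CC/C(C)=C/CBr | intermediate
12 | hypotaurine | NCCS(=O)O | starting material
13 | hypotaurocyamine (2-guanidinoethanesulfinic acid) | NC(N)=NCCS(=O)O | intermediate
14 | agelasidine C | CC1=CCC[C@@H](C)[C@]1(C)CC/C(C)=C/CC/C(C)=C/CS(=O)(=O)CCN=C(N)N | target

## Summary

Total steps: 11 (ring fragment 4, chain fragment 3, coupling 1, end game 2, sulfinate partner 1).

Longest linear sequence: 7 steps (Steps 1, 2, 3, 4, 8, 9, 11) from 2,6-dimethylbenzoic acid.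

Three steps most likely to fail, each with a fallback:

- **Step 2 (desymmetrising hydrogenation).** Risks are low ee, over-reduction, or a sluggish reaction at the hindered olefin next to the quaternary carbon. Fallback: give up catalytic enantiocontrol. Run the carboxylate-directed (or, on the alcohol from LiAlH4 reduction of 2, hydroxyl-directed) mono-hydrogenation with achiral Crabtree catalyst, which still secures the cis-dimethyl relative configuration, then resolve racemic acid 3 by crystallising its salt with (R)- or (S)-1-phenylethylamine.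
- **Step 8 (neopentyl organometallic/allylic coupling).** Risks are rearrangement of the homoallylic organometallic or SN2′ leakage. Fallback: change the bond formed. Oxidise 4 to the aldehyde, methylenate with Ph3P=CH2, hydroborate the vinyl group with 9-BBN, and B-alkyl Suzuki couple with tert-butyl{[(2E,6E)-7-iodo-3-methylocta-2,6-dien-1-yl]oxy}dimethylsilane, so the C2′–C3′ bond is made instead.
- **Step 11 (sulfinate alkylation with the unprotected zwitterion).** Risks are poor mutual solubility of the two partners, O-alkylation, or solvolysis of the bromide. Fallback: build the sulfone by oxidation. Alkylate N-Boc-cysteamine thiolate with 11, oxidise the sulfide to the sulfone chemoselectively (catalytic ammonium molybdate/H2O2), remove Boc under non-protic conditions (TMSOTf/2,6-lutidine), and guanylate the amine with 1H-pyrazole-1-carboxamidine.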